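**Retrosynthetic overview**
- The nitrogen ring is closed last by forming the C3–N bond: a nitrile-derived N-lithio ketimine adds asymmetrically (6-endo) to an ortho (E)-propenyl group, which also sets C3; the C1 methyl comes from MeLi addition to the aryl nitrile.
- The biaryl nitrile comes from a Negishi coupling of an arylzinc (benzonitrile metalated between its two OMe groups) with a 2-bromonaphthalene MOM ether.
- The naphthalene comes from anionic benzannulation of an ortho-allyl benzamide (from 2-methoxy-4-methylbenzoic acid), MOM capture of the naphtholate, then directed bromination.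
- The benzonitrile comes from 1-bromo-3,5-dimethoxybenzene by electrophilic cyanation and Suzuki propenylation.
- Ring order: second naphthalene ring, then the biaryl axis, then the nitrogen ring.

Assumption: the biaryl axis (three ortho substituents, no axial descriptor in the SMILES) is taken as freely rotating at room temperature, so only C3 (S) is controlled.

**Step 1**
Reactants: 1 2-methoxy-4-methylbenzoic acid
Product: 3 N,N-diethyl-2-methoxy-4-methylbenzamide, via acid chloride 2 (not isolated)
Conditions: SOCl2, DMF (cat.), toluene, 70 °C; then Et2NH, aq. NaOH, CH2Cl2, 0 °C → rt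
Reagents that add atoms: diethylamine, CCNCC
Why: Acid chloride formation followed by Schotten–Baumann amidation is routine for benzoic acids and installs the tertiary amide that serves as directing group in step 2 and as the internal electrophile in step 3.

**Step 2**
Reactants: 3 N,N-diethyl-2-methoxy-4-methylbenzamide
Product: 6 N,N-diethyl-2-methoxy-4-methyl-6-(prop-2-en-1-yl)benzamide, via ortho-lithiated amide 4 (not isolated), via arylmagnesium bromide 5 (not isolated)
Conditions: s-BuLi, TMEDA, THF, −78 °C; MgBr2·OEt2, −78 → −20 °C; allyl bromide, −20 °C → rt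
Reagents that add atoms: allyl bromide, C=CCBr
Why: Directed ortho-metalation, in which the diethylamide outranks OMe so only the free position ortho to the amide is lithiated, and transmetalation to the Grignard reagent gives clean allylation without halogen–metal exchange.

**Step 3**
Reactants: 6 N,N-diethyl-2-methoxy-4-methyl-6-(prop-2-en-1-yl)benzamide
Product: 8 8-methoxy-1-(methoxymethoxy)-6-methylnaphthalene, via lithium naphtholate 7 (not isolated)
Conditions: MeLi (1.5 equiv), THF, −78 °C → rt; then MOMCl (3 equiv), 0 °C → rt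
Reagents that add atoms: chloromethyl methyl ether, COCCl
Why: Anionic benzannulation of an ortho-allylbenzamide (Snieckus type), in which the benzylic/allylic anion acylates on the hindered amide through its terminal carbon, LiNEt2 is lost and tautomerisation gives naphtholate 7, which is O-alkylated in the same flask (Williamson etherification).

**Step 4**
Reactants: 8 8-methoxy-1-(methoxymethoxy)-6-methylnaphthalene
Product: 10 2-bromo-8-methoxy-1-(methoxymethoxy)-6-methylnaphthalene, via 2-lithionaphthalene 9 (not isolated)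
Conditions: n-BuLi, TMEDA, Et2O, 0 °C; then BrCH2CH2Br, −78 °C → rt
Reagents that add atoms: 1,2-dibromoethane, BrCCBr
Why: Directed ortho-metalation, in which the MOM ether is the strongest directing group and C2 is its only free ortho position (C8 is blocked, C7 is flanked by OMe and methyl), and the aryllithium is brominated by 1,2-dibromoethane with loss of ethene.

**Step 5**
Reactants: 11 1-bromo-3,5-dimethoxybenzene
Product: 13 2-bromo-4,6-dimethoxybenzonitrile, via N-chlorosulfonyl amide 12 (not isolated)
Conditions: ClSO2NCO, CH2Cl2, 0 °C → rt; then DMF, 0 °C → rt; ice-water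
Reagents that add atoms: chlorosulfonyl isocyanate, O=C=NS(=O)(=O)Cl
Why: Electrophilic aromatic substitution with chlorosulfonyl isocyanate followed by DMF-induced loss of chlorosulfonic acid (one-pot arene cyanation), expected at the position para to one OMe and ortho to the other, by analogy with Vilsmeier formylation of 11.

**Step 6**
Reactants: 13 2-bromo-4,6-dimethoxybenzonitrile
Product: 14 2,4-dimethoxy-6-[(E)-prop-1-en-1-yl]benzonitrile
Conditions: (E)-propenylboronic acid pinacol ester, Pd(dppf)Cl2 (3 mol%), K2CO3, 1,4-dioxane/H2O, 85 °C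
Reagents that add atoms: 4,4,5,5-tetramethyl-2-[(E)-prop-1-en-1-yl]-1,3,2-dioxaborolane, C/C=C/B1OC(C)(C)C(C)(C)O1
Why: Suzuki–Miyaura coupling of an aryl bromide activated by the ortho nitrile, with retention of the (E) geometry of the alkenylboronate.

**Step 7**
Reactants: 14 2,4-dimethoxy-6-[(E)-prop-1-en-1-yl]benzonitrile; 10 2-bromo-8-methoxy-1-(methoxymethoxy)-6-methylnaphthalene
Product: 16 2,4-dimethoxy-3-[8-methoxy-1-(methoxymethoxy)-6-methylnaphthalen-2-yl]-6-[(E)-prop-1-en-1-yl]benzonitrile, via arylzinc chloride 15 (not isolated)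
Conditions: 14 (1.3 equiv), ZnCl2, lithium 2,2,6,6-tetramethylpiperidide (from the amine and n-BuLi), THF, −78 → −40 °C; then 10, Pd(OAc)2 (3 mol%), SPhos (6 mol%), 60 °C
Reagents that add atoms: none
Why: Directed metalation with in situ zinc trapping followed by Negishi coupling, in which the only C–H flanked by two OMe groups is removed kinetically by the hindered amide base and zincated before the nitrile or propenyl group can react, and Pd/SPhos is a proven system for tri-ortho-substituted biaryls.

**Step 8**
Reactants: 16 2,4-dimethoxy-3-[8-methoxy-1-(methoxymethoxy)-6-methylnaphthalen-2-yl]-6-[(E)-prop-1-en-1-yl]benzonitrile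
Product: 20 (3S)-7-(1-hydroxy-8-methoxy-6-methylnaphthalen-2-yl)-6,8-dimethoxy-1,3-dimethyl-3,4-dihydroisoquinoline, via N-lithio ketimine 17 (not isolated), via C4-lithio dihydroisoquinoline 18 (not isolated), via MOM ether 19 (not isolated)
Conditions: MeLi (1.2 equiv), C2-symmetric 2,2'-(propane-2,2-diyl)bis(4-isopropyl-4,5-dihydrooxazole) (1.3 equiv, enantiomer as required for the 3S product), toluene/Et2O, −78 → 20 °C; MeOH; then 3 M HCl, MeOH, 45 °C; aq. NaHCO3
Reagents that add atoms: methyllithium, C[Li]
Why: Proposed new method: MeLi adds once to the nitrile (1,2-addition) to give N-lithio ketimine 17, whose bis(oxazoline)-bound N–Li unit adds across the ortho (E)-propenyl C=C in a 6-endo-trig syn-aminolithiation (N to the methyl-bearing carbon C3, Li to benzylic C4), the only mode that gives a carbanion stabilised by the arene and the ortho C=N; trading a C=C π bond for a C–N σ bond between anions of similar basicity should make the closure exergonic and slow to reverse below 20 °C, so the chiral ligand on lithium selects kinetically between the two helical transition states and is used as whichever enantiomer delivers N to the Si face of C3, which with the (E)-alkene gives (3S) (the sense of induction must be confirmed on a model, and both ligand enantiomers are equally available); MeOH protonates 18 to 19 and HCl/MeOH removes the MOM group by acetal exchange while the cyclic imine is protected as its iminium salt; the closest known reaction types are the chiral bis(oxazoline)/lithium amide asymmetric intramolecular hydroamination of amino-styrenes and the achiral cascade of RLi addition to 2-alkenylbenzonitriles with N-cyclisation to isoquinolines.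

**Compound list**
1 | 2-methoxy-4-methylbenzoic acid | COc1cc(C)ccc1C(=O)O | starting material
2 | 2-methoxy-4-methylbenzoyl chloride | COc1cc(C)ccc1C(=O)Cl | intermediate
3 | N,N-diethyl-2-methoxy-4-methylbenzamide | CCN(CC)C(=O)c1ccc(C)cc1OC | intermediate
4 | [2-(diethylcarbamoyl)-3-methoxy-5-methylphenyl]lithium | CCN(CC)C(=O)c1c([Li])cc(C)cc1OC | intermediate
5 | [2-(diethylcarbamoyl)-3-methoxy-5-methylphenyl]magnesium bromide | CCN(CC)C(=O)c1c([Mg]Br)cc(C)cc1OC | intermediate
6 | N,N-diethyl-2-methoxy-4-methyl-6-(prop-2-en-1-yl)benzamide | CCN(CC)C(=O)c1c(CC=C)cc(C)cc1OC | intermediate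
7 | lithium 8-methoxy-6-methylnaphthalen-1-olate | [Li]Oc1cccc2cc(C)cc(OC)c12 | intermediate
8 | 8-methoxy-1-(methoxymethoxy)-6-methylnaphthalene | COCOc1cccc2cc(C)cc(OC)c12 | intermediate
9 | [8-methoxy-1-(methoxymethoxy)-6-methylnaphthalen-2-yl]lithium | COCOc1c([Li])ccc2cc(C)cc(OC)c12 | intermediate
10 | 2-bromo-8-methoxy-1-(methoxymethoxy)-6-methylnaphthalene | COCOc1c(Br)ccc2cc(C)cc(OC)c12 | intermediate
11 | 1-bromo-3,5-dimethoxybenzene | COc1cc(Br)cc(OC)c1 | starting material
12 | 2-bromo-N-(chlorosulfonyl)-4,6-dimethoxybenzamide | COc1cc(Br)c(C(=O)NS(=O)(=O)Cl)c(OC)c1 | intermediate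
13 | 2-bromo-4,6-dimethoxybenzonitrile | COc1cc(Br)c(C#N)c(OC)c1 | intermediate
14 | 2,4-dimethoxy-6-[(E)-prop-1-en-1-yl]benzonitrile | C/C=C/c1cc(OC)cc(OC)c1C#N | intermediate
15 | {3-cyano-2,6-dimethoxy-4-[(E)-prop-1-en-1-yl]phenyl}zinc chloride | C/C=C/c1cc(OC)c([Zn]Cl)c(OC)c1C#N | intermediate
16 | 2,4-dimethoxy-3-[8-methoxy-1-(methoxymethoxy)-6-methylnaphthalen-2-yl]-6-[(E)-prop-1-en-1-yl]benzonitrile | C/C=C/c1cc(OC)c(-c2ccc3cc(C)cc(OC)c3c2OCOC)c(OC)c1C#N | intermediate
17 | N-lithio ketimine of the methyl aryl ketone derived from 16 (MeLi adduct of the nitrile, (E)-propenyl intact) | C/C=C/c1cc(OC)c(-c2ccc3cc(C)cc(OC)c3c2OCOC)c(OC)c1C(C)=N[Li] | intermediate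
18 | (3S)-4-lithio-7-[8-methoxy-1-(methoxymethoxy)-6-methylnaphthalen-2-yl]-6,8-dimethoxy-1,3-dimethyl-3,4-dihydroisoquinoline (delocalised benzylic lithium) | COc1cc2c(c(OC)c1-c1ccc3cc(C)cc(OC)c3c1OCOC)C(C)=N[C@@H](C)C2[Li] | intermediate
19 | (3S)-7-[8-methoxy-1-(methoxymethoxy)-6-methylnaphthalen-2-yl]-6,8-dimethoxy-1,3-dimethyl-3,4-dihydroisoquinoline | COc1cc2c(c(OC)c1-c1ccc3cc(C)cc(OC)c3c1OCOC)C(C)=N[C@@H](C)C2 | intermediate
20 | (3S)-7-(1-hydroxy-8-methoxy-6-methylnaphthalen-2-yl)-6,8-dimethoxy-1,3-dimethyl-3,4-dihydroisoquinoline | COc1cc2c(c(OC)c1-c1ccc3cc(C)cc(OC)c3c1O)C(C)=N[C@@H](C)C2 | target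

**Step count and risk**
Total steps: 8. Longest linear sequence: 6 steps (1, 2, 3, 4, 7, 8); the arene branch (steps 5 and 6) joins at step 7.

Steps most likely to fail:

Step 8 (proposed new asymmetric ring closure; risks are low enantioselectivity, C- instead of N-cyclisation of the tautomeric aza-enolate, or no closure). The fallback uses known chemistry with the stereocentre taken from L-alaninol; it sets out from 13 (and uses 10) and comes back at 20. Commercial tert-butyl N-[(2S)-1-iodopropan-2-yl]carbamate is treated with zinc dust in DMF to give [(2S)-2-(tert-butoxycarbonylamino)propyl]zinc iodide F1. Negishi coupling of F1 with 13 (Pd2(dba)3, SPhos, DMF, 40 °C) gives tert-butyl N-[(2S)-1-(2-cyano-3,5-dimethoxyphenyl)propan-2-yl]carbamate F2. Zincation as in step 7, with 2.5 equiv of the lithium amide because the first equivalent removes the carbamate N–H, gives the N-lithiated arylzinc chloride F3. F3 is coupled with 10 (Pd(OAc)2, SPhos) to give the biaryl carbamate nitrile F4. MeLi (2.5 equiv) converts F4 into the dilithiated ketimine F5. HCl/MeOH then cleaves Boc and MOM and hydrolyses the ketimine to the amino ketone F6, which closes to 20 by intramolecular imine condensation on neutralisation.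

Step 7 (metalation beside a nitrile and a propenyl group, then a hindered coupling in one flask). The fallback reverses the polarity and separates metalation from coupling; it sets out from 14 and 8 and comes back at 16. Arylzinc 15, made at −78 °C as in step 7, is quenched with iodine and purified as 3-iodo-2,4-dimethoxy-6-[(E)-prop-1-en-1-yl]benzonitrile F7. MOM ether 8 is lithiated to 9 as in step 4 and transmetalated with ZnCl2 to [8-methoxy-1-(methoxymethoxy)-6-methylnaphthalen-2-yl]zinc chloride F8. Negishi coupling of F7 with F8 (Pd(OAc)2, SPhos, THF, 50 °C) gives 16; step 4 is then not needed.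

Step 3 (one-flask annulation and O-alkylation of a peri-chelated, hindered naphtholate). The fallback isolates the naphthol and introduces bromine electrophilically instead of by metalation; it sets out from 6 and comes back at 10. Naphtholate 7 is quenched with aqueous NH4Cl to give 8-methoxy-6-methylnaphthalen-1-ol F9. Amine-directed ortho-bromination (Br2, tert-butylamine, toluene, −70 °C) gives 2-bromo-8-methoxy-6-methylnaphthalen-1-ol F10. MOMCl/NaH in DMF then gives 10, bypassing 8 and step 4.

**Further compounds**
F1 | step 8 | [(2S)-2-(tert-butoxycarbonylamino)propyl]zinc iodide | CC(C)(C)OC(=O)N[C@@H](C)C[Zn]I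
F2 | step 8 | tert-butyl N-[(2S)-1-(2-cyano-3,5-dimethoxyphenyl)propan-2-yl]carbamate | CC(C)(C)OC(=O)N[C@@H](C)Cc1cc(OC)cc(OC)c1C#N
F3 | step 8 | N-lithiated {4-[(2S)-2-(tert-butoxycarbonylamino)propyl]-3-cyano-2,6-dimethoxyphenyl}zinc chloride | CC(C)(C)OC(=O)N([Li])[C@@H](C)Cc1cc(OC)c([Zn]Cl)c(OC)c1C#N
F4 | step 8 | tert-butyl N-[(2S)-1-{2-cyano-3,5-dimethoxy-4-[8-methoxy-1-(methoxymethoxy)-6-methylnaphthalen-2-yl]phenyl}propan-2-yl]carbamate | CC(C)(C)OC(=O)N[C@@H](C)Cc1cc(OC)c(-c2ccc3cc(C)cc(OC)c3c2OCOC)c(OC)c1C#N
F5 | step 8 | dilithiated ketimine from F4 (N-lithio carbamate, N-lithio methyl ketimine) | CC(C)(C)OC(=O)N([Li])[C@@H](C)Cc1cc(OC)c(-c2ccc3cc(C)cc(OC)c3c2OCOC)c(OC)c1C(C)=N[Li]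
F6 | step 8 | 1-{6-[(2S)-2-aminopropyl]-3-(1-hydroxy-8-methoxy-6-methylnaphthalen-2-yl)-2,4-dimethoxyphenyl}ethan-1-one | N[C@@H](C)Cc1cc(OC)c(-c2ccc3cc(C)cc(OC)c3c2O)c(OC)c1C(C)=O
F7 | step 7 | 3-iodo-2,4-dimethoxy-6-[(E)-prop-1-en-1-yl]benzonitrile | C/C=C/c1cc(OC)c(I)c(OC)c1C#N
F8 | step 7 | [8-methoxy-1-(methoxymethoxy)-6-methylnaphthalen-2-yl]zinc chloride | COCOc1c([Zn]Cl)ccc2cc(C)cc(OC)c12
F9 | step 3 | 8-methoxy-6-methylnaphthalen-1-ol | COc1cc(C)cc2cccc(O)c12
F10 | step 3 | 2-bromo-8-methoxy-6-methylnaphthalen-1-ol | COc1cc(C)cc2ccc(Br)c(O)c12
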